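Remark on the chemistry: the SMILES of the target, of the acetophenone precursor and of the key-step product were checked atom by atom and agree with one another (ring A1 maps onto the 2,6-dimethoxy-4-oxyphenoxy unit, with O1 para and O5/O7 ortho to the ether carbon), so no structure is corrected; the only changes are that the two fluorines are kept until flavone 1 is complete and that the 1,3-diketone of flavone 1 is made by a one-flask C-aroylation.

## Structural features

Isocryptomerin is an achiral biflavone. Two 2-arylchromen-4-one units, flavone 1 (ring A1, pyranone ring C1, ring B1) and flavone 2 (ring A2, pyranone ring C2, ring B2), are joined by one diaryl ether oxygen between C6 of ring A1 and C4' of ring B2. Flavone 1 carries O5–H, O7–Me and a 4'-hydroxyl on ring B1; flavone 2 carries O5–H and O7–H. There is no stereocentre, so the task is one of regiochemistry and of telling five phenolic oxygens apart, only one of which (O7 of flavone 1) is methylated. The ether-bearing C6 of ring A1 lies between the oxygenated carbons C5 and C7 on a ring with five substituents, which makes this aryl–oxygen bond the most crowded in the molecule. Fragile elements are the free phenols, both pyranones (opened by hydroxide), and the 5-hydroxy-6-aryloxy pattern of ring A1, which can isomerise to the 8-aryloxy series (Wessely–Moser rearrangement) if ring C1 opens while both ortho oxygens are free. The real difficulty is to build two differently oxygenated flavones on either side of a hindered diaryl ether and to release four hydroxyls at the end while one methyl ether stays. The key step exploits ring A2: O1, O5 and O7 are ortho, ortho and para to C4a, the carbon that bears the C4 carbonyl, so all three C–O bonds can be made by nucleophilic aromatic substitution on a 2,4,6-trifluorobenzoyl group, the first one intramolecularly to close ring C2.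

## Logic of the disconnections

**17 ⇒ 16.** The cuts are three O–benzyl bonds (O5 and O7 of flavone 2, O4' of ring B1) and the O5–methyl bond of flavone 1. The last operation should only remove carbon from oxygen under non-hydrolytic conditions, so that no pyranone opens and no Wessely–Moser isomerisation can occur. The gain is that all four phenols stay masked to the end, with the methyl ether that must remain already in place. The forward step must cleave benzyl ethers and the carbonyl-chelated methyl ether but leave the non-chelated O7 methyl ether.

**16 ⇒ 15.** The cuts are the C5–O and C7–O bonds of ring A2, which become C–F bonds. The exchange is placed after the construction of flavone 1 so that ring A2 stays electron-poor and free of acid-labile ethers during the acidic and electrophilic steps 5, 6 and 8. The gain is that fluorine acts as a small, inert mask for two hydroxyls through four steps. The forward step must displace fluoride twice with an alkoxide without exchanging the methoxy groups of flavone 1 or opening either pyranone.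

**15 ⇒ 14.** The cut is O1–C2 of ring C1. It opens the pyranone to a 2-hydroxyaryl 1,3-diketone, whose closure is a standard dehydration. The demand is that only one phenolic oxygen stands ortho to the diketone; this is met because the other ortho oxygen is a methyl ether.

**14 ⇒ 12 + 13.** The cut is the C2–C3 bond of flavone 1, between the acetyl methyl carbon and the aroyl carbon. It separates ring B1 as a purchasable acyl donor. The forward step must acylate the enolate carbon in the presence of a phenoxide and two activated C–F bonds.

**12 ⇒ 10 (through 11).** The cut is the C4–C4a bond of flavone 1, the aryl–acetyl bond. The two positions ortho to the free hydroxyl of 10 are equivalent, so no regiochemical choice arises. The forward step must acylate ring A1 only; the fluorinated ring A2 and ring B2 are deactivated.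

**10 ⇒ 9.** The cut is the O–CH2 bond of the methoxymethyl acetal. This is a protecting-group step; the phenol must be masked through the key step and released before acylation. The demand is mild acid only.

**9 ⇒ 6 + 7 (through 8).** The cuts are C3–C4 and O1–C8a of flavone 2. This removes ring C2 and all of ring A2 in one operation and leads back to a simple aryl methyl ketone and a symmetric acyl chloride. The forward step must give C- and not O-acylation, must stop at monoacylation, and must close on an ortho fluorine; the symmetry of 7 removes the last question.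

**6 ⇒ 5.** The cut is the O–CH2 bond of the acetal, now in the protecting direction. The group chosen must withstand amide base, enolates and an acyl chloride, which an acetal does.

**5 ⇒ 3 (through 4).** The aryl C–O bond of the future O1 of flavone 1 is traced back to an aryl–CHO bond. This allows ring A1 to be bought with its oxygen pattern already differentiated. The forward oxidation must insert oxygen at the aldehyde and spare the methyl ketone.

**3 ⇒ 1 + 2.** The cut is the diaryl ether bond between oxygen and C4' of ring B2. It divides the precursor into two cheap arenes. The forward step asks a hindered phenoxide to displace fluoride para to an acetyl group while aldehyde and ketone stay apart.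

## Other disconnections considered

**Alternative 1:** The cut runs through ring B2 itself, at C3'–C4' and C5'–C6'. C4' (with its ether oxygen) and C5' come from an alkyne, and the other four carbons from a 2-pyranone whose ester marks C1'.
- Forward step: methyl coumalate A3 and the aryl ethynyl ether A2 would combine in an inverse-electron-demand [4+2] cycloaddition, and decarboxylative aromatisation would give the para-aryloxybenzoate A1.
- In its favour: the para relation of ether and ester follows from the polarisation of both partners, the conditions are neutral and metal-free, and the crowded oxygen of ring A1 is attached to a two-carbon unit, so no hindered phenoxide attacks an arene.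
- Against it here: A2 needs two further operations from its phenol (vinylation with a chloroalkene, then base-induced elimination) and is a sensitive electron-rich alkyne. A1 is a benzoate, not the methyl ketone that the enolate chemistry needs. The cycloaddition forms no bond of either pyranone, so it can only be added to a flavone synthesis.
- Comparison: on structure the two plans are equal in how ring A1 is delivered, while the chosen plan simply buys ring B2 as 2. On mechanism the pericyclic route is the better one for steric tolerance at the ether oxygen, and it avoids the aldol risk of step 1. On step economy it is worse: about four steps plus an ester-to-ketone adjustment to reach the stage of 6, against three.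

**Alternative 2:** The cut runs through ring A1 at C4a–C5 and C7–C8. C8, C8a and C4a (with esters on C8 and C4a) come from dimethyl 3-oxopentanedioate A6; C5, C6 and C7 (with the aryloxy group on C6) come from the aryloxymalonate A5.
- Forward step: alkoxide-mediated double Claisen condensation of the two α-carbons of A6 with the two ester groups of A5, then enolisation, would give the phloroglucinol diester A4.
- In its favour: the aryloxy group is placed between two oxygenated carbons by construction, the crowded ether is made beforehand by a simple SN2 etherification, and ring B2 arrives with a carboxyl carbon for flavone 2.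
- Against it here: A4 has two equivalent hydroxyls (future O5 and O7) and two equivalent esters (future C4a and C8), and the target needs all of them different. One hydroxyl must be methylated, one ester turned into the C4 carbonyl and the other removed, so desymmetrisation would be statistical or need extra protection. Ring C1 could then close on either ortho hydroxyl and give the 8-aryloxy isomer as well. Hot alkoxide also puts the tert-butyl ester and the malonate (retro-Claisen cleavage) at risk.
- Comparison: on structure the chosen plan is ahead, because 1 supplies ring A1 with two methoxy groups, a free hydroxyl and a formyl group as latent O1. On mechanism the two are equal in using a symmetric ring to remove regiochemistry from the ring-forming step, and the alternative is the better one in how the hindered ether is made. On step economy the alternative is worse, since differentiating three hydroxyls and two esters would cost more than steps 1 to 3 together.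

**Alternative 3:** The cut is the C2=C3 double bond of pyranone ring C1.
- Forward step: the acylmethylene phosphorane A8, which carries the aroyl ester on the neighbouring phenolic oxygen, would be heated so that the ylide carbon olefinates the ester carbonyl (intramolecular Wittig reaction), giving flavone A7.
- In its favour: the closure is neutral, needs neither strong acid nor strong base, leaves benzyl ethers alone, and its regiochemistry is fixed by the position of the ester.
- Against it here: ester carbonyls are reluctant Wittig acceptors, so long heating is needed. A8 takes about three operations from an acetophenone (α-halogenation, phosphonium salt formation, O-aroylation with deprotonation) against two from 12 to 15, and a stoichiometric phosphine oxide is formed. A7 carries bromine on ring B2, so flavone 2 would have to be built later by metal-catalysed C–C bond formation at C1' on a finished flavone.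
- Comparison: on structure the two are equal, since both close ring C1 on the only free ortho oxygen and keep O5 as a methyl ether. On mechanism the Wittig closure is the better one for mildness and would let benzyl ethers enter ring A2 early. On step economy it is worse by one to two steps, and building flavone 1 first gives up fluorine as a mask for O5 and O7. It remains a possible substitute for steps 7 and 8.

Key step: step 4

## Route

Step 1
Reactants: 1 syringaldehyde (4-hydroxy-3,5-dimethoxybenzaldehyde); 2 4'-fluoroacetophenone
Product: 3 4-(4-acetylphenoxy)-3,5-dimethoxybenzaldehyde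
Conditions: K2CO3 (2 equiv), DMSO, 120 °C (1 in slight excess)
Reagents that add atoms: none
Why: Nucleophilic aromatic substitution (addition–elimination): the phenoxide of 1 adds para to the acetyl group of 2, which stabilises the Meisenheimer intermediate, and fluoride leaves. The formyl group of 1 is a poor aldol acceptor while its ring carries the phenoxide, and the slight excess of 1 keeps little enolisable 2 beside the product.

Step 2
Reactants: 3 4-(4-acetylphenoxy)-3,5-dimethoxybenzaldehyde
Product: 5 1-[4-(4-hydroxy-2,6-dimethoxyphenoxy)phenyl]ethanone, via aryl formate 4 (not isolated)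
Conditions: mCPBA (1.2 equiv), CH2Cl2, 0 °C → rt; then K2CO3, MeOH, rt
Reagents that add atoms: mCPBA, O=C(OO)c1cccc(Cl)c1
Why: Baeyer–Villiger oxidation of the aldehyde (Dakin-type): the peracid adds to the formyl group and the 3,4,5-trioxygenated aryl group migrates to oxygen to give formate 4, which methanolysis cleaves. The aryl methyl ketone reacts much more slowly with peracid at rt and should be left.

Step 3
Reactants: 5 1-[4-(4-hydroxy-2,6-dimethoxyphenoxy)phenyl]ethanone
Product: 6 1-{4-[2,6-dimethoxy-4-(methoxymethoxy)phenoxy]phenyl}ethanone
Conditions: MOMCl, iPr2NEt, CH2Cl2, 0 °C → rt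
Reagents that add atoms: chloromethyl methyl ether (MOMCl), COCCl
Why: O-Alkylation of the phenol (methoxymethyl protection). The acetal is inert to amide base, enolates and acyl chloride in step 4 and comes off with dilute acid.

Step 4
Reactants: 6 1-{4-[2,6-dimethoxy-4-(methoxymethoxy)phenoxy]phenyl}ethanone; 7 2,4,6-trifluorobenzoyl chloride
Product: 9 5,7-difluoro-2-{4-[2,6-dimethoxy-4-(methoxymethoxy)phenoxy]phenyl}chromen-4-one, via 1,3-diketone 8 (not isolated)
Conditions: LiN(SiMe3)2 (2.2 equiv), THF, −78 °C; 7 (1.05 equiv), −78 °C → rt; then 65 °C
Reagents that add atoms: none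
Why: LiN(SiMe3)2 converts 6 into its lithium enolate, whose carbon attacks acyl chloride 7 and forms the C3–C4 bond; the 1,3-diketone 8 is deprotonated at once by the second equivalent of base, which also guards it against a second acylation. On warming, the enolate oxygen on the aryl-ketone side adds to a fluorine-bearing carbon ortho to the trifluorobenzoyl carbonyl, the charge of the Meisenheimer intermediate is taken up by that carbonyl, and loss of fluoride forms O1–C8a. Pyranone ring C2 thus closes by a 6-endo-trig addition–elimination (intramolecular SNAr), in which the attacked carbon and the carbon that takes up the charge both lie in the new ring. The closest known reaction type is the one-pot C-acylation of ketone enolates with 2-fluorobenzoyl chlorides followed by SNAr cyclisation to flavones. No stereocentre is formed. C- over O-acylation is secured by the tight lithium–oxygen pairing in THF at low temperature, and monoacylation by formation of the diketonate. The regiochemistry of closure is not in question, because both ortho fluorines of the symmetric 2,4,6-trifluorophenyl ring are equivalent and the para fluorine cannot be reached by the tethered oxygen. The C5 and C7 fluorines remain as masked hydroxyls, and the acetal, the methyl ethers and the diaryl ether are inert to the conditions.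

Step 5
Reactants: 9 5,7-difluoro-2-{4-[2,6-dimethoxy-4-(methoxymethoxy)phenoxy]phenyl}chromen-4-one
Product: 10 5,7-difluoro-2-[4-(4-hydroxy-2,6-dimethoxyphenoxy)phenyl]chromen-4-one
Conditions: HCl (cat.), MeOH/THF, 50 °C
Reagents that add atoms: none
Why: Acid-catalysed acetal cleavage with methanol as trap for the formaldehyde unit. The electron-poor difluorochromone, the aryl methyl ethers and the diaryl ether are stable to dilute acid.

Step 6
Reactants: 10 5,7-difluoro-2-[4-(4-hydroxy-2,6-dimethoxyphenoxy)phenyl]chromen-4-one
Product: 12 2-[4-(3-acetyl-4-hydroxy-2,6-dimethoxyphenoxy)phenyl]-5,7-difluorochromen-4-one, via difluoroboron chelate 11 (not isolated)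
Conditions: BF3·OEt2, AcOH, 85 °C; then aq. NaOAc, 60 °C
Reagents that add atoms: acetic acid, CC(=O)O
Why: Friedel–Crafts acetylation ortho to a phenol (Fries-type): the two positions ortho to the hydroxyl of 10 are equivalent and each is activated by one ortho and one para methoxy group, while ring A2 (two fluorines and a carbonyl) and ring B2 are deactivated. The product is held as chelate 11, which prevents a second acylation, and aqueous NaOAc releases 12.

Step 7
Reactants: 12 2-[4-(3-acetyl-4-hydroxy-2,6-dimethoxyphenoxy)phenyl]-5,7-difluorochromen-4-one; 13 4-(benzyloxy)benzoyl chloride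
Product: 14 1-[4-(benzyloxy)phenyl]-3-{3-[4-(5,7-difluoro-4-oxochromen-2-yl)phenoxy]-6-hydroxy-2,4-dimethoxyphenyl}propane-1,3-dione
Conditions: LiN(SiMe3)2 (3.3 equiv), THF, −78 → −20 °C; 13, −78 → 0 °C; aq. HCl
Reagents that add atoms: none
Why: Direct C-aroylation of the lithium dianion of a 2-hydroxyacetophenone, the one-flask form of the Baker–Venkataraman route to 1,3-diketones. The chelated lithium phenoxide is a poor nucleophile, the enolate carbon reacts with 13 at low temperature, and the third equivalent of base stores the product as its diketonate; the bulky amide should not displace the aryl fluorides below 0 °C.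

Step 8
Reactants: 14 1-[4-(benzyloxy)phenyl]-3-{3-[4-(5,7-difluoro-4-oxochromen-2-yl)phenoxy]-6-hydroxy-2,4-dimethoxyphenyl}propane-1,3-dione
Product: 15 2-[4-(benzyloxy)phenyl]-6-[4-(5,7-difluoro-4-oxochromen-2-yl)phenoxy]-5,7-dimethoxychromen-4-one
Conditions: H2SO4 (cat.), AcOH, 90 °C
Reagents that add atoms: none
Why: Acid-catalysed cyclodehydration of a 2-hydroxyaryl 1,3-diketone, the ring-closing stage of the Baker–Venkataraman flavone synthesis: the phenol adds to the distal carbonyl and water is lost, closing ring C1. Because the other ortho oxygen is a methyl ether, only the 6-aryloxy isomer can form.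

Step 9
Reactants: 15 2-[4-(benzyloxy)phenyl]-6-[4-(5,7-difluoro-4-oxochromen-2-yl)phenoxy]-5,7-dimethoxychromen-4-one
Product: 16 2-[4-(benzyloxy)phenyl]-6-{4-[5,7-bis(benzyloxy)-4-oxochromen-2-yl]phenoxy}-5,7-dimethoxychromen-4-one
Conditions: BnOH, NaH, THF, 0 °C; then 15, rt → 65 °C
Reagents that add atoms: benzyl alcohol, OCc1ccccc1
Why: Twofold nucleophilic aromatic substitution: benzyloxide adds at C7 (para) and C5 (ortho) to the carbonyl-bearing C4a of ring A2 and fluoride leaves. Fluoride is a far better leaving group in SNAr than the methoxy groups of flavone 1, and 15 has no acidic proton, so only the two C–F bonds should be exchanged.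

Step 10
Reactants: 16 2-[4-(benzyloxy)phenyl]-6-{4-[5,7-bis(benzyloxy)-4-oxochromen-2-yl]phenoxy}-5,7-dimethoxychromen-4-one
Product: 17 isocryptomerin, 6-[4-(5,7-dihydroxy-4-oxochromen-2-yl)phenoxy]-5-hydroxy-2-(4-hydroxyphenyl)-7-methoxychromen-4-one
Conditions: BCl3, C6HMe5, CH2Cl2, −78 °C → rt; MeOH quench
Reagents that add atoms: none
Why: Lewis-acid ether cleavage: BCl3 removes the three benzyl groups at low temperature, with pentamethylbenzene trapping the benzyl cations so that ring A2 is not C-benzylated. On warming it cleaves only the O5 methyl ether of flavone 1, because boron is chelated between O5 and the C4 carbonyl; the non-chelated O7 methyl ether and the diaryl ether should remain.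

## Compound list

1 | syringaldehyde (4-hydroxy-3,5-dimethoxybenzaldehyde) | COc1cc(C=O)cc(OC)c1O | starting material
2 | 4'-fluoroacetophenone | CC(=O)c1ccc(F)cc1 | starting material
3 | 4-(4-acetylphenoxy)-3,5-dimethoxybenzaldehyde | COc1cc(C=O)cc(OC)c1Oc1ccc(C(C)=O)cc1 | intermediate
4 | 4-(4-acetylphenoxy)-3,5-dimethoxyphenyl formate | O=COc1cc(OC)c(Oc2ccc(C(C)=O)cc2)c(OC)c1 | intermediate (not isolated)
5 | 1-[4-(4-hydroxy-2,6-dimethoxyphenoxy)phenyl]ethanone | CC(=O)c1ccc(Oc2c(OC)cc(O)cc2OC)cc1 | intermediate
6 | 1-{4-[2,6-dimethoxy-4-(methoxymethoxy)phenoxy]phenyl}ethanone | COCOc1cc(OC)c(Oc2ccc(C(C)=O)cc2)c(OC)c1 | intermediate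
7 | 2,4,6-trifluorobenzoyl chloride | O=C(Cl)c1c(F)cc(F)cc1F | starting material
8 | 1-{4-[2,6-dimethoxy-4-(methoxymethoxy)phenoxy]phenyl}-3-(2,4,6-trifluorophenyl)propane-1,3-dione | COCOc1cc(OC)c(Oc2ccc(C(=O)CC(=O)c3c(F)cc(F)cc3F)cc2)c(OC)c1 | intermediate (not isolated)
9 | 5,7-difluoro-2-{4-[2,6-dimethoxy-4-(methoxymethoxy)phenoxy]phenyl}chromen-4-one | COCOc1cc(OC)c(Oc2ccc(-c3cc(=O)c4c(F)cc(F)cc4o3)cc2)c(OC)c1 | intermediate
10 | 5,7-difluoro-2-[4-(4-hydroxy-2,6-dimethoxyphenoxy)phenyl]chromen-4-one | COc1cc(O)cc(OC)c1Oc1ccc(-c2cc(=O)c3c(F)cc(F)cc3o2)cc1 | intermediate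
11 | difluoroboron chelate of 12 (2,2-difluoro-5,7-dimethoxy-4-methyl-1,3,2-benzodioxaborinine zwitterion carrying the 4-(5,7-difluoro-4-oxochromen-2-yl)phenoxy group at C6) | CC1=[O+][B-](F)(F)Oc2cc(OC)c(Oc3ccc(-c4cc(=O)c5c(F)cc(F)cc5o4)cc3)c(OC)c21 | intermediate (not isolated)
12 | 2-[4-(3-acetyl-4-hydroxy-2,6-dimethoxyphenoxy)phenyl]-5,7-difluorochromen-4-one | CC(=O)c1c(O)cc(OC)c(Oc2ccc(-c3cc(=O)c4c(F)cc(F)cc4o3)cc2)c1OC | intermediate
13 | 4-(benzyloxy)benzoyl chloride | O=C(Cl)c1ccc(OCc2ccccc2)cc1 | starting material
14 | 1-[4-(benzyloxy)phenyl]-3-{3-[4-(5,7-difluoro-4-oxochromen-2-yl)phenoxy]-6-hydroxy-2,4-dimethoxyphenyl}propane-1,3-dione | O=C(CC(=O)c1c(O)cc(OC)c(Oc2ccc(-c3cc(=O)c4c(F)cc(F)cc4o3)cc2)c1OC)c1ccc(OCc2ccccc2)cc1 | intermediate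
15 | 2-[4-(benzyloxy)phenyl]-6-[4-(5,7-difluoro-4-oxochromen-2-yl)phenoxy]-5,7-dimethoxychromen-4-one | COc1cc2oc(-c3ccc(OCc4ccccc4)cc3)cc(=O)c2c(OC)c1Oc1ccc(-c2cc(=O)c3c(F)cc(F)cc3o2)cc1 | intermediate
16 | 2-[4-(benzyloxy)phenyl]-6-{4-[5,7-bis(benzyloxy)-4-oxochromen-2-yl]phenoxy}-5,7-dimethoxychromen-4-one | COc1cc2oc(-c3ccc(OCc4ccccc4)cc3)cc(=O)c2c(OC)c1Oc1ccc(-c2cc(=O)c3c(OCc4ccccc4)cc(OCc4ccccc4)cc3o2)cc1 | intermediate
17 | isocryptomerin, 6-[4-(5,7-dihydroxy-4-oxochromen-2-yl)phenoxy]-5-hydroxy-2-(4-hydroxyphenyl)-7-methoxychromen-4-one (achiral) | COc1cc2oc(-c3ccc(O)cc3)cc(=O)c2c(O)c1Oc1ccc(-c2cc(=O)c3c(O)cc(O)cc3o2)cc1 | target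

## Step count and least certain steps

Total step count: 10. Longest linear sequence: 10 steps, from 1 to 17; 2, 7 and 13 are bought and enter in steps 1, 4 and 7.

**Step 4 (key step).** The most likely failure is O-acylation of the enolate or a second acylation of the diketonate where 7 is locally in excess, followed by sluggish ring closure because the lithium diketonate is a tightly chelated, weak nucleophile in THF. Fallback, from 6 back to 9: the lithium enolate of 6 is added to 2,4,6-trifluorobenzaldehyde at −78 °C (aldol addition) to give racemic 1-{4-[2,6-dimethoxy-4-(methoxymethoxy)phenoxy]phenyl}-3-hydroxy-3-(2,4,6-trifluorophenyl)propan-1-one F1. Oxidation with Dess–Martin periodinane gives diketone 8, now isolated, and K2CO3 in MeCN at 60 °C closes the ring to 9.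

**Step 1.** The hindered, formyl-deactivated phenoxide may substitute slowly, and at the temperature needed the aldehyde of the product may undergo Claisen–Schmidt condensation with a methyl ketone. Fallback, from 1 back to 6, which also removes the reliance of step 2 on aryl migration in a moderately electron-rich ring:
- O-benzylation of 1 (BnBr, K2CO3, DMF) gives 4-(benzyloxy)-3,5-dimethoxybenzaldehyde F2.
- mCPBA gives 4-(benzyloxy)-3,5-dimethoxyphenyl formate F3, and methanolysis gives 4-(benzyloxy)-3,5-dimethoxyphenol F4.
- MOMCl and iPr2NEt give 2-(benzyloxy)-1,3-dimethoxy-5-(methoxymethoxy)benzene F5.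
- Hydrogenolysis (H2, Pd/C, EtOAc) gives 2,6-dimethoxy-4-(methoxymethoxy)phenol F6.
- The electron-rich phenoxide of F6 is arylated with 2 (K2CO3, DMSO, 120 °C), with no aldehyde present, to give 6.

**Step 7.** The phenoxide may be O-aroylated without acyl transfer to carbon, or the enolate or amide may displace an activated fluoride on warming. Fallback, from 12 back to 15, which also bypasses step 8: acid-mediated Claisen–Schmidt condensation of 12 with 4-(benzyloxy)benzaldehyde (BF3·OEt2, dioxane, rt) gives (2E)-3-[4-(benzyloxy)phenyl]-1-{3-[4-(5,7-difluoro-4-oxochromen-2-yl)phenoxy]-6-hydroxy-2,4-dimethoxyphenyl}prop-2-en-1-one F7. Oxidative cyclisation of this 2'-hydroxychalcone (I2 cat., DMSO, 120 °C) gives 15.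

**Step 9.** The second exchange at C5 may stall once the first benzyloxy group has made ring A2 less electrophilic, and forcing it invites exchange of the activated methoxy groups of flavone 1 or alkoxide opening of a pyranone. Fallback, from 12 back to 16, with the exchange made before flavone 1 exists:
- NaH and BnOH in THF convert 12 into 1-(3-{4-[5,7-bis(benzyloxy)-4-oxochromen-2-yl]phenoxy}-6-hydroxy-2,4-dimethoxyphenyl)ethanone F8; the phenoxide is deactivated by chelation to the acetyl group.
- Dianion aroylation with 13 as in step 7 gives 1-[4-(benzyloxy)phenyl]-3-(3-{4-[5,7-bis(benzyloxy)-4-oxochromen-2-yl]phenoxy}-6-hydroxy-2,4-dimethoxyphenyl)propane-1,3-dione F9.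
- Cyclodehydration with TsOH in toluene at 80 °C gives 16.

**Step 10.** Cleavage of the chelated O5 methyl ether may be incomplete at a temperature low enough to spare the O7 methyl ether, or ring A2 may be C-benzylated if cation trapping is incomplete. Fallback, from 16 back to 17: hydrogenolysis (H2, Pd/C, THF/MeOH) removes the three benzyl groups reductively to give 6-[4-(5,7-dihydroxy-4-oxochromen-2-yl)phenoxy]-2-(4-hydroxyphenyl)-5,7-dimethoxychromen-4-one F10. Chelation-controlled monodemethylation at O5 with AlCl3 in MeCN at 50 °C then gives 17.

## Further compounds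

F1 | step 4 | racemic 1-{4-[2,6-dimethoxy-4-(methoxymethoxy)phenoxy]phenyl}-3-hydroxy-3-(2,4,6-trifluorophenyl)propan-1-one | COCOc1cc(OC)c(Oc2ccc(C(=O)CC(O)c3c(F)cc(F)cc3F)cc2)c(OC)c1
F2 | step 1 | 4-(benzyloxy)-3,5-dimethoxybenzaldehyde | COc1cc(C=O)cc(OC)c1OCc1ccccc1
F3 | step 1 | 4-(benzyloxy)-3,5-dimethoxyphenyl formate | O=COc1cc(OC)c(OCc2ccccc2)c(OC)c1
F4 | step 1 | 4-(benzyloxy)-3,5-dimethoxyphenol | COc1cc(O)cc(OC)c1OCc1ccccc1
F5 | step 1 | 2-(benzyloxy)-1,3-dimethoxy-5-(methoxymethoxy)benzene | COCOc1cc(OC)c(OCc2ccccc2)c(OC)c1
F6 | step 1 | 2,6-dimethoxy-4-(methoxymethoxy)phenol | COCOc1cc(OC)c(O)c(OC)c1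
F7 | step 7 | (2E)-3-[4-(benzyloxy)phenyl]-1-{3-[4-(5,7-difluoro-4-oxochromen-2-yl)phenoxy]-6-hydroxy-2,4-dimethoxyphenyl}prop-2-en-1-one | O=C(/C=C/c1ccc(OCc2ccccc2)cc1)c1c(O)cc(OC)c(Oc2ccc(-c3cc(=O)c4c(F)cc(F)cc4o3)cc2)c1OC
F8 | step 9 | 1-(3-{4-[5,7-bis(benzyloxy)-4-oxochromen-2-yl]phenoxy}-6-hydroxy-2,4-dimethoxyphenyl)ethanone | CC(=O)c1c(O)cc(OC)c(Oc2ccc(-c3cc(=O)c4c(OCc5ccccc5)cc(OCc5ccccc5)cc4o3)cc2)c1OC
F9 | step 9 | 1-[4-(benzyloxy)phenyl]-3-(3-{4-[5,7-bis(benzyloxy)-4-oxochromen-2-yl]phenoxy}-6-hydroxy-2,4-dimethoxyphenyl)propane-1,3-dione | O=C(CC(=O)c1c(O)cc(OC)c(Oc2ccc(-c3cc(=O)c4c(OCc5ccccc5)cc(OCc5ccccc5)cc4o3)cc2)c1OC)c1ccc(OCc2ccccc2)cc1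
F10 | step 10 | 6-[4-(5,7-dihydroxy-4-oxochromen-2-yl)phenoxy]-2-(4-hydroxyphenyl)-5,7-dimethoxychromen-4-one | COc1cc2oc(-c3ccc(O)cc3)cc(=O)c2c(OC)c1Oc1ccc(-c2cc(=O)c3c(O)cc(O)cc3o2)cc1
A1 | alternative 1 | methyl 4-[4-(benzyloxy)-2,6-dimethoxyphenoxy]benzoate | COC(=O)c1ccc(Oc2c(OC)cc(OCc3ccccc3)cc2OC)cc1
A2 | alternative 1 | 5-(benzyloxy)-2-(ethynyloxy)-1,3-dimethoxybenzene | C#COc1c(OC)cc(OCc2ccccc2)cc1OC
A3 | alternative 1 | methyl coumalate (methyl 2-oxo-2H-pyran-5-carboxylate) | COC(=O)c1ccc(=O)oc1
A4 | alternative 2 | dimethyl 5-[4-(tert-butoxycarbonyl)phenoxy]-2,4,6-trihydroxybenzene-1,3-dicarboxylate | COC(=O)c1c(O)c(C(=O)OC)c(O)c(Oc2ccc(C(=O)OC(C)(C)C)cc2)c1O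
A5 | alternative 2 | dimethyl 2-[4-(tert-butoxycarbonyl)phenoxy]propanedioate | COC(=O)C(Oc1ccc(C(=O)OC(C)(C)C)cc1)C(=O)OC
A6 | alternative 2 | dimethyl 3-oxopentanedioate | COC(=O)CC(=O)CC(=O)OC
A7 | alternative 3 | 2-[4-(benzyloxy)phenyl]-6-(4-bromophenoxy)-5,7-dimethoxychromen-4-one | COc1cc2oc(-c3ccc(OCc4ccccc4)cc3)cc(=O)c2c(OC)c1Oc1ccc(Br)cc1
A8 | alternative 3 | 4-(4-bromophenoxy)-3,5-dimethoxy-2-[(triphenyl-λ5-phosphanylidene)acetyl]phenyl 4-(benzyloxy)benzoate | COc1cc(OC(=O)c2ccc(OCc3ccccc3)cc2)c(C(=O)C=P(c2ccccc2)(c2ccccc2)c2ccccc2)c(OC)c1Oc1ccc(Br)cc1
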